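**Strategy**

Both halves of the target come from one monomer, 8-bromo-penta-O-benzyl-(+)-gallocatechin. The route rests on the bond from C4 of the upper pyran ring to C6 of the lower A ring. One portion of the monomer is oxidised at C4 and acetylated at O3; TMSOTf ionises it to a C4 cation stabilised by O1, O5 and O7 of its A ring and bridged on the β face by the 3-acetate. Unchanged monomer captures this cation in one Friedel–Crafts operation: bromine at C8 leaves C6, flanked by O5 and O7, as the only free A-ring carbon, and the bridge forces α attack, setting C4 3,4-trans. Hydrogenolysis then removes benzyl groups and bromines together.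

Key step: step 5

Remark: (+)-gallocatechin is taken as a purchasable single enantiomer, and the ether in 4 and 5 is drawn as the 4β (4S) epimer expected by analogy with benzylated catechins; this centre is ionised in step 5, so its configuration does not reach the target.

**Route**

Step 1
Reactants: 1 (+)-gallocatechin
Product: 2 5,7,3',4',5'-penta-O-benzyl-(+)-gallocatechin
Conditions: BnBr (5.5 equiv), K2CO3, degassed DMF, Ar, 0 °C to rt
Reagents that add atoms: benzyl bromide, BrCc1ccccc1
Why: Williamson etherification, in which carbonate deprotonates only the five phenols so that the secondary 3-OH should stay free and no stereocentre is touched.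

Step 2
Reactants: 2 5,7,3',4',5'-penta-O-benzyl-(+)-gallocatechin
Product: 3 8-bromo-5,7,3',4',5'-penta-O-benzyl-(+)-gallocatechin
Conditions: NBS (1.0 equiv), CH2Cl2, −78 to −20 °C
Reagents that add atoms: N-bromosuccinimide, O=C1CCC(=O)N1Br
Why: Electrophilic aromatic bromination, which should go to C8 because it is the most nucleophilic and less hindered carbon of the phloroglucinol-type A ring (ortho to O1 and O7, para to O5), while the tribenzyloxyphenyl B ring is less activated.

Step 3
Reactants: 3 8-bromo-5,7,3',4',5'-penta-O-benzyl-(+)-gallocatechin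
Product: 4 (2R,3S,4S)-8-bromo-4-(2-ethoxyethoxy)-5,7,3',4',5'-penta-O-benzylgallocatechin (4β-ether, 3-OH free)
Conditions: DDQ (2 equiv), 2-ethoxyethanol (10 equiv), CH2Cl2, rt
Reagents that add atoms: 2-ethoxyethanol, CCOCCO
Why: DDQ benzylic C–H oxidation (oxidative etherification), in which hydride abstraction from C4 gives the A-ring-stabilised quinone methide cation that the alcohol should trap from the β face, the simple benzyl ethers being inert to DDQ at room temperature.

Step 4
Reactants: 4 (2R,3S,4S)-8-bromo-4-(2-ethoxyethoxy)-5,7,3',4',5'-penta-O-benzylgallocatechin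
Product: 5 (2R,3S,4S)-3-O-acetyl-8-bromo-4-(2-ethoxyethoxy)-5,7,3',4',5'-penta-O-benzylgallocatechin
Conditions: Ac2O, pyridine, DMAP (cat.), rt
Reagents that add atoms: acetic anhydride, CC(=O)OC(C)=O
Why: DMAP-catalysed acylation of the secondary 3-OH under basic conditions that leave the acid-labile C4 ether untouched, installing the participating group needed in step 5.

Step 5
Reactants: 5 (2R,3S,4S)-3-O-acetyl-8-bromo-4-(2-ethoxyethoxy)-5,7,3',4',5'-penta-O-benzylgallocatechin (donor); 3 8-bromo-5,7,3',4',5'-penta-O-benzyl-(+)-gallocatechin (nucleophile, 3 equiv, excess recovered)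
Product: 7 protected dimer (both units 8-bromo-penta-O-benzyl; upper unit 3-O-acetyl), via C3–C4 acetoxonium triflate 6 (not isolated)
Conditions: TMSOTf (0.2 equiv), 4 Å MS, CH2Cl2, −78 °C; Et3N quench
Reagents that add atoms: none
Why: TMSOTf ionises the C4–O bond of 5 to a C4 cation that is stabilised as a quinone methide-type oxocarbenium by O1, O5 and O7 of its A ring and is bridged by the carbonyl oxygen of the 3β-acetate as the cis-fused acetoxonium 6; C6 of 3 then attacks C4 and the arenium ion loses its proton (Friedel–Crafts alkylation). The closest known reaction type is the Lewis acid-mediated condensation of 3-O-acyl-4-alkoxyflavans with benzylated flavan-3-ols that builds B-type proanthocyanidin dimers, used here with a halogen-blocked nucleophile. No ring of the product is closed; the transient five-membered dioxolenium ring of 6 closes by neighbouring-group attack of the acetate carbonyl oxygen on C4 and is opened again by the arene. The new stereocentre C4 is controlled by the 3β-acetate: its β-face bridge leaves only the α face open, so the aryl group should enter trans to O3 and give the 2,3-trans-3,4-trans junction. The step needs C6 rather than C8 attack in the nucleophile and no chain growth through the donor; the bromine at C8 of 3 leaves C6, between O5 and O7, as the only free A-ring carbon, and the bromine at C8 of 5 removes the most nucleophilic carbon of the donor and of the upper unit of 7. The excess of 3 should outcompete the equally hindered C6–H of donor and product.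

Step 6
Reactants: 7 protected dimer (both units 8-bromo-penta-O-benzyl; upper unit 3-O-acetyl)
Product: 8 protected dimer (both units 8-bromo-penta-O-benzyl; both 3-OH free)
Conditions: NaOMe (cat.), MeOH/THF, rt
Reagents that add atoms: none
Why: Zemplén transesterification should remove the single secondary acetate, since aryl bromides, benzyl ethers and the interflavan bond are stable to catalytic methoxide and the fully O-benzylated flavan units cannot epimerise at C2.

Step 7
Reactants: 8 protected dimer (both units 8-bromo-penta-O-benzyl)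
Product: 9 target (upper unit 2R,3S,4R; lower unit 2R,3S)
Conditions: H2 (1 atm), 20% Pd(OH)2/C, NaOAc (2.2 equiv), THF/MeOH/H2O, rt; filter under Ar, lyophilise, Sephadex LH-20
Reagents that add atoms: none
Why: Catalytic hydrogenolysis should cleave the ten benzyl ethers and hydrodebrominate both C8–Br bonds in one operation, the acetate buffering the HBr so that the acid-labile interflavan bond is not cleaved and no stereocentre is affected.

**Compound list**

1 | (+)-gallocatechin, (2R,3S)-2-(3,4,5-trihydroxyphenyl)chromane-3,5,7-triol | Oc1cc(O)c2c(c1)O[C@H](c1cc(O)c(O)c(O)c1)[C@@H](O)C2 | starting material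
2 | 5,7,3',4',5'-penta-O-benzyl-(+)-gallocatechin, (2R,3S)-5,7-bis(benzyloxy)-2-[3,4,5-tris(benzyloxy)phenyl]chroman-3-ol | C(Oc1cc(OCc3ccccc3)c2c(c1)O[C@H](c1cc(OCc3ccccc3)c(OCc3ccccc3)c(OCc3ccccc3)c1)[C@@H](O)C2)c1ccccc1 | intermediate
3 | 8-bromo-5,7,3',4',5'-penta-O-benzyl-(+)-gallocatechin, (2R,3S)-5,7-bis(benzyloxy)-8-bromo-2-[3,4,5-tris(benzyloxy)phenyl]chroman-3-ol | C(Oc1cc(OCc3ccccc3)c2c(c1Br)O[C@H](c1cc(OCc3ccccc3)c(OCc3ccccc3)c(OCc3ccccc3)c1)[C@@H](O)C2)c1ccccc1 | intermediate
4 | (2R,3S,4S)-5,7-bis(benzyloxy)-8-bromo-4-(2-ethoxyethoxy)-2-[3,4,5-tris(benzyloxy)phenyl]chroman-3-ol (4β-ether, cis to 3-OH) | C(Oc1cc(OCc3ccccc3)c2c(c1Br)O[C@H](c1cc(OCc3ccccc3)c(OCc3ccccc3)c(OCc3ccccc3)c1)[C@@H](O)[C@H]2OCCOCC)c1ccccc1 | intermediate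
5 | (2R,3S,4S)-5,7-bis(benzyloxy)-8-bromo-4-(2-ethoxyethoxy)-2-[3,4,5-tris(benzyloxy)phenyl]chroman-3-yl acetate | C(Oc1cc(OCc3ccccc3)c2c(c1Br)O[C@H](c1cc(OCc3ccccc3)c(OCc3ccccc3)c(OCc3ccccc3)c1)[C@@H](OC(C)=O)[C@H]2OCCOCC)c1ccccc1 | intermediate
6 | C3–C4 cis-fused 2-methyl-1,3-dioxolan-2-ylium (acetoxonium) triflate of the donor, bridge on the β face | C(Oc1cc(OCc3ccccc3)c2c(c1Br)O[C@H](c1cc(OCc3ccccc3)c(OCc3ccccc3)c(OCc3ccccc3)c1)[C@@H](OC(C)=[O+]4)[C@H]24)c1ccccc1.[O-]S(=O)(=O)C(F)(F)F | intermediate
7 | protected dimer (both units 8-bromo-5,7,3',4',5'-penta-O-benzyl; upper unit 3-O-acetyl, 2,3-trans-3,4-trans) | C(Oc1cc(OCc3ccccc3)c2c(c1Br)O[C@H](c1cc(OCc3ccccc3)c(OCc3ccccc3)c(OCc3ccccc3)c1)[C@@H](OC(C)=O)[C@@H]2c1c(OCc3ccccc3)c(Br)c2c(c1OCc3ccccc3)C[C@H](O)[C@@H](c1cc(OCc3ccccc3)c(OCc3ccccc3)c(OCc3ccccc3)c1)O2)c1ccccc1 | intermediate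
8 | protected dimer (both units 8-bromo-5,7,3',4',5'-penta-O-benzyl; both 3-OH free) | C(Oc1cc(OCc3ccccc3)c2c(c1Br)O[C@H](c1cc(OCc3ccccc3)c(OCc3ccccc3)c(OCc3ccccc3)c1)[C@@H](O)[C@@H]2c1c(OCc3ccccc3)c(Br)c2c(c1OCc3ccccc3)C[C@H](O)[C@@H](c1cc(OCc3ccccc3)c(OCc3ccccc3)c(OCc3ccccc3)c1)O2)c1ccccc1 | intermediate
9 | target (upper unit 2R,3S,4R; lower unit 2R,3S) | Oc1cc(O)c2c(c1)O[C@H](c1cc(O)c(O)c(O)c1)[C@@H](O)[C@@H]2c1c(O)cc2c(c1O)C[C@H](O)[C@@H](c1cc(O)c(O)c(O)c1)O2 | target

**Totals and risks**

Total step count: 7. Longest linear sequence: 7 steps (1 → 2 → 3 → 4 → 5 → 7 → 8 → 9); the second partner, 3, enters step 5 after 2 steps.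

Steps most likely to fail:

1. Step 5. The hindered, bromine-deactivated C6 of 3 may capture the cation too slowly, so that the donor condenses with itself through its own C6, the product grows further, or α-facial control is incomplete under the strong Lewis acid.

2. Step 3. Hydride abstraction from the bromine-deactivated A ring may be slow, leading to incomplete conversion or over-oxidation at C4 to the ketone. Fallback, setting out from 2: the order of oxidation and halogenation is inverted. DDQ and 2-ethoxyethanol in CH2Cl2 act on the more electron-rich, bromine-free 2 to give the 4β-(2-ethoxyethoxy) ether F1. F1 is then brominated at C8 with NBS in CH2Cl2 at −78 °C over solid NaHCO3. The route is rejoined at 4.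

3. Step 7. Hydrodebromination may stall through bromide poisoning of the catalyst, or the HBr released may cleave the interflavan bond and prolong exposure of the pyrogallol rings. Fallback, setting out from 8: the halogens are removed first by a radical chain reduction with Bu3SnH and AIBN in toluene at 90 °C, giving the halogen-free deca-O-benzyl dimer F2. F2 is then hydrogenolysed without any additive (H2, Pd(OH)2/C, THF/MeOH/H2O). The route is rejoined at 9.

Further compounds
F1 | step 3 | (2R,3S,4S)-5,7-bis(benzyloxy)-4-(2-ethoxyethoxy)-2-[3,4,5-tris(benzyloxy)phenyl]chroman-3-ol | C(Oc1cc(OCc3ccccc3)c2c(c1)O[C@H](c1cc(OCc3ccccc3)c(OCc3ccccc3)c(OCc3ccccc3)c1)[C@@H](O)[C@H]2OCCOCC)c1ccccc1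
F2 | step 7 | protected dimer (both units 5,7,3',4',5'-penta-O-benzyl) | C(Oc1cc(OCc3ccccc3)c2c(c1)O[C@H](c1cc(OCc3ccccc3)c(OCc3ccccc3)c(OCc3ccccc3)c1)[C@@H](O)[C@@H]2c1c(OCc3ccccc3)cc2c(c1OCc3ccccc3)C[C@H](O)[C@@H](c1cc(OCc3ccccc3)c(OCc3ccccc3)c(OCc3ccccc3)c1)O2)c1ccccc1
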